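**Strategy.** The carbocycle of the target (C4a, C5, C6, C7, C8, C8a; chromane numbering) is a dearomatised acylphloroglucinol whose C7–C6 edge is a 5-methylhex-4-enoyl unit. Cutting C7–C8 and C5–C6 leaves an enantiopure 2-methyldihydropyranone that carries an ethyl group (future C8 with its methyl) on C8a and a methyl ester (future C5) on C4a. In one flask its γ-dienolate is C-acylated and the new ketone closes onto the ester, a biomimetic Claisen–Dieckmann annulation that delivers the fully substituted aromatic chromanone with every substituent placed unambiguously. A catalyst-controlled dearomatising geranylation at C8 then creates the quaternary centre.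

Key step: step 6

Remark: the bicyclic compounds are numbered as chromanes; the face preferred by the diphosphine ligand in step 8 is to be established on the first run.

**Step 1**
Reactants: 1 (3S)-3-hydroxybutanoic acid
Product: 2 tert-butyldimethylsilyl (3S)-3-[(tert-butyldimethylsilyl)oxy]butanoate
Conditions: TBSCl (2.3 equiv), imidazole (5 equiv), DMF, 0 °C to rt
Reagents that add atoms: tert-butyldimethylsilyl chloride, C[Si](C)(Cl)C(C)(C)C
Why: Standard bis-silylation of a hydroxy acid to the silyl ether silyl ester, which leaves the stereocentre untouched.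

**Step 2**
Reactants: 2 tert-butyldimethylsilyl (3S)-3-[(tert-butyldimethylsilyl)oxy]butanoate
Product: 3 (3S)-3-[(tert-butyldimethylsilyl)oxy]butanoyl chloride
Conditions: (COCl)2 (1.2 equiv), DMF (cat.), CH2Cl2, 0 °C to rt; volatiles removed, used crude
Reagents that add atoms: oxalyl chloride, O=C(Cl)C(=O)Cl
Why: The Vilsmeier-type chloroiminium reagent converts a silyl ester directly into the acid chloride under neutral conditions, so the secondary silyl ether and the stereocentre survive.

**Step 3**
Reactants: 3 (3S)-3-[(tert-butyldimethylsilyl)oxy]butanoyl chloride; 4 methyl 3-oxopentanoate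
Product: 5 methyl (5S)-5-[(tert-butyldimethylsilyl)oxy]-3-oxo-2-propanoylhexanoate
Conditions: 4, MgCl2 (1.0 equiv), pyridine (2.0 equiv), CH2Cl2, 0 °C; then 3, 0 °C to rt
Reagents that add atoms: none
Why: C-acylation of the magnesium-chelated enolate of a β-keto ester by an acid chloride (soft enolisation), in which the chelate suppresses O-acylation and the weak base avoids β-elimination of the silyloxy group.

**Step 4**
Reactants: 5 methyl (5S)-5-[(tert-butyldimethylsilyl)oxy]-3-oxo-2-propanoylhexanoate
Product: 7 methyl (2S)-6-ethyl-2-methyl-4-oxo-3,4-dihydro-2H-pyran-5-carboxylate, via hydroxy triketo ester 6 (not isolated)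
Conditions: HF (48% aq.), MeCN, 0 °C to rt
Reagents that add atoms: none
Why: Desilylation frees the alcohol, which adds to the propanoyl carbonyl (the only ketone that gives a six-membered hemiketal) and loses water under acid to the vinylogous ester (cyclodehydration to a 2,3-dihydro-4H-pyran-4-one), while C2 keeps its S configuration because no bond to it is broken.

**Step 5**
Reactants: 8 5-methylhex-4-enoic acid
Product: 9 1-(1H-imidazol-1-yl)-5-methylhex-4-en-1-one
Conditions: 1,1′-carbonyldiimidazole (1.05 equiv), CH2Cl2, rt; brief cold-water wash, dried, concentrated, used without purification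
Reagents that add atoms: 1,1′-carbonyldiimidazole, O=C(n1ccnc1)n1ccnc1
Why: Standard activation of a carboxylic acid as its N-acylimidazole, an acyl donor that favours C- over O-acylation of stabilised enolates.

**Step 6**
Reactants: 7 methyl (2S)-6-ethyl-2-methyl-4-oxo-3,4-dihydro-2H-pyran-5-carboxylate; 9 1-(1H-imidazol-1-yl)-5-methylhex-4-en-1-one
Product: 11 (2S)-5,7-dihydroxy-2,8-dimethyl-6-(3-methylbut-2-en-1-yl)-2,3-dihydro-4H-chromen-4-one, via γ-acylated keto ester 10 (not isolated)
Conditions: LiN(SiMe3)2 (1.05 equiv), THF, −78 °C; 9 (1.05 equiv), −78 °C; LiN(SiMe3)2 (2.3 equiv), −78 °C to rt; 1 M HCl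
Reagents that add atoms: none
Why: LiN(SiMe3)2 removes a proton from the ethyl CH2, which is vinylogous to both the C4 ketone and the ester, and the lithium dienolate is acylated at this γ-carbon by the N-acylimidazole (C7–C8 bond); the anion of 10 is deprotonated again at the methylene on the far side of the new ketone, that carbanion attacks the ring ester (C5–C6 bond), and loss of methoxide and enolisation give the phenol. The closest known reaction types are the γ-C-acylation of vinylogous-ester dienolates with N-acylimidazoles and the Claisen cyclisation of polyketo esters to acylphloroglucinols, the ring closure that a type 3 polyketide synthase performs. The single new ring is closed in the 6-(enolexo)-exo-trig mode onto the ester carbonyl. No stereocentre is created, and C2 should be retained because the only anion formed next to the heterocycle is the γ-dienolate, which cannot expel the ring oxygen. The step needs γ- over C3-deprotonation, secured by the double activation and by ester-directed lithiation of the cis alkyl group, and γ-C- over α-C- or O-acylation, secured by the fully substituted α-carbon and the reversibility of O-acylation by an imidazolide. Closure onto the ester and not aldol addition to C4 is secured because only the Claisen path ends in an aromatic, doubly deprotonated product, the bridged aldol adduct being strained and reversible.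

**Step 7**
Reactants: 12 geraniol
Product: 13 (2E)-3,7-dimethylocta-2,6-dien-1-yl methyl carbonate
Conditions: ClCO2Me (1.2 equiv), pyridine (1.5 equiv), CH2Cl2, 0 °C
Reagents that add atoms: methyl chloroformate, COC(=O)Cl
Why: Standard acylation of a primary allylic alcohol to the mixed carbonate, with the E alkene unaffected.

**Step 8**
Reactants: 11 (2S)-5,7-dihydroxy-2,8-dimethyl-6-(3-methylbut-2-en-1-yl)-2,3-dihydro-4H-chromen-4-one; 13 (2E)-3,7-dimethylocta-2,6-dien-1-yl methyl carbonate
Product: 14 (2S,8R)-8-[(2E)-3,7-dimethylocta-2,6-dien-1-yl]-5-hydroxy-2,8-dimethyl-6-(3-methylbut-2-en-1-yl)-2,3-dihydro-4H-chromene-4,7(8H)-dione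
Conditions: Pd2(dba)3·CHCl3 (2.5 mol %, zerovalent palladium; dba = dibenzylideneacetone), trans-N,N′-bis[2-(diphenylphosphino)benzoyl]cyclohexane-1,2-diamine (7.5 mol %, the enantiomer that gives the 8R configuration), 13 (1.0 equiv), 1,4-dioxane, rt
Reagents that add atoms: none
Why: Tsuji–Trost-type catalytic asymmetric allylic dearomatisation, in which methoxide released from the carbonate deprotonates the 7-OH, the phenoxide attacks the unsubstituted terminus of the π-geranyl complex of divalent palladium through the methyl-bearing C8 (less hindered than the prenyl-bearing C6, O-allylation being reversible), and the chiral pocket of the diphosphine, not the remote C2 centre, selects the face of the planar nucleophile and so sets C8 as R.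

**Compound list**

1 | (3S)-3-hydroxybutanoic acid | C[C@H](O)CC(=O)O | starting material
2 | tert-butyldimethylsilyl (3S)-3-[(tert-butyldimethylsilyl)oxy]butanoate | C[C@H](O[Si](C)(C)C(C)(C)C)CC(=O)O[Si](C)(C)C(C)(C)C | intermediate
3 | (3S)-3-[(tert-butyldimethylsilyl)oxy]butanoyl chloride | C[C@H](O[Si](C)(C)C(C)(C)C)CC(=O)Cl | intermediate
4 | methyl 3-oxopentanoate | CCC(=O)CC(=O)OC | starting material
5 | methyl (5S)-5-[(tert-butyldimethylsilyl)oxy]-3-oxo-2-propanoylhexanoate | CCC(=O)C(C(=O)OC)C(=O)C[C@H](C)O[Si](C)(C)C(C)(C)C | intermediate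
6 | methyl (5S)-5-hydroxy-3-oxo-2-propanoylhexanoate (not isolated) | CCC(=O)C(C(=O)OC)C(=O)C[C@H](C)O | intermediate
7 | methyl (2S)-6-ethyl-2-methyl-4-oxo-3,4-dihydro-2H-pyran-5-carboxylate | CCC1=C(C(=O)OC)C(=O)C[C@H](C)O1 | intermediate
8 | 5-methylhex-4-enoic acid | CC(C)=CCCC(=O)O | starting material
9 | 1-(1H-imidazol-1-yl)-5-methylhex-4-en-1-one | CC(C)=CCCC(=O)n1ccnc1 | intermediate
10 | methyl (2S)-2-methyl-6-(7-methyl-3-oxooct-6-en-2-yl)-4-oxo-3,4-dihydro-2H-pyran-5-carboxylate (not isolated, both side-chain epimers, present as its enolate) | CC(C)=CCCC(=O)C(C)C1=C(C(=O)OC)C(=O)C[C@H](C)O1 | intermediate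
11 | (2S)-5,7-dihydroxy-2,8-dimethyl-6-(3-methylbut-2-en-1-yl)-2,3-dihydro-4H-chromen-4-one | Cc1c(O)c(CC=C(C)C)c(O)c2c1O[C@@H](C)CC2=O | intermediate
12 | geraniol, (2E)-3,7-dimethylocta-2,6-dien-1-ol | CC(C)=CCC/C(C)=C/CO | starting material
13 | (2E)-3,7-dimethylocta-2,6-dien-1-yl methyl carbonate | CC(C)=CCC/C(C)=C/COC(=O)OC | intermediate
14 | (2S,8R)-8-[(2E)-3,7-dimethylocta-2,6-dien-1-yl]-5-hydroxy-2,8-dimethyl-6-(3-methylbut-2-en-1-yl)-2,3-dihydro-4H-chromene-4,7(8H)-dione | CC(C)=CCC/C(C)=C/C[C@@]1(C)C(=O)C(CC=C(C)C)=C(O)C2=C1O[C@@H](C)CC2=O | target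

**Totals.** Total step count: 8. Longest linear sequence: 6 steps (1, 2, 3, 4, 6, 8).

**Steps most likely to fail**

Step 8. The phenoxide may attack through C6 or through oxygen instead of C8, the ligand may discriminate poorly between the two faces of C8, the product enol may be allylated a second time, and the E alkene may partly isomerise in the π-allyl complex. The fallback installs the geranyl group before the ring is made, so that the annulation itself creates the quaternary carbon and no regiochemical question arises. It sets out from 4. Its dianion (NaH, then n-BuLi, THF, 0 °C) is alkylated at the γ-carbon with geranyl bromide to give methyl (6E)-4,7,11-trimethyl-3-oxododeca-6,10-dienoate F1. C-acylation of F1 with 3 (MgCl2, pyridine, CH2Cl2) should give the silyloxy triketo ester F2. HF in MeCN should then give, through the hydroxy triketo ester F3 (not isolated), the dihydropyranone F4. Treatment of F4 with LiN(SiMe3)2 (2.2 equiv) and 9 as in step 6 should pass through the γ-acylated keto ester F5 (not isolated) and close directly to 14. The C8 epimer F6 is expected alongside, since nothing controls C8 here, and would be removed by preparative HPLC. The route is rejoined at 14.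

Step 6. Deprotonation may occur at C3 instead of the ethyl group, followed by β-elimination of the ring oxygen (ring opening and loss of the C2 configuration). The dienolate may also be O-acylated, or the sequence may stop at the stabilised enolate of 10 so that the ring does not close. The fallback replaces the acyl-transfer agent by a ketene and drops the strong base. It sets out from 7 and 8. Acid 8 is converted into 5-methylhex-4-enoyl chloride F7 ((COCl)2, cat. DMF, CH2Cl2). F7 is dehydrochlorinated in the flask by i-Pr2NEt to 5-methylhexa-1,4-dien-1-one F8 (the prenyl ketene) in the presence of the magnesium dienolate of 7 (MgBr2·OEt2, i-Pr2NEt, CH2Cl2, 0 °C to rt; soft enolisation at the most acidic γ-position). Addition of the γ-carbon to the ketene carbonyl gives directly the enolate on the carbon that must attack the ester, so both bonds again form in one operation. The route is rejoined at 11.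

Step 4. After desilylation the hydroxyl may lactonise onto the methyl ester instead of condensing with the propanoyl carbonyl, or the triacylmethane may lose an acyl group by retro-Claisen cleavage in the aqueous acid. The fallback makes the C2–O1 bond by conjugate addition and sets C2 by a catalyst instead of taking it from the chiral pool. It sets out from 4. C-acylation with (E)-but-2-enoyl chloride (MgCl2, pyridine, CH2Cl2) should give methyl (4E)-3-oxo-2-propanoylhex-4-enoate F9. Its enol then adds to the enone in a 6-endo-trig oxa-Michael cyclisation under a cinchona-alkaloid-derived bifunctional thiourea (quinine- or quinidine-derived, chosen for the S configuration; toluene, −20 °C). The route is rejoined at 7.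

**Further compounds**

F1 | step 8 | methyl (6E)-4,7,11-trimethyl-3-oxododeca-6,10-dienoate | CC(C)=CCC/C(C)=C/CC(C)C(=O)CC(=O)OC
F2 | step 8 | methyl (5S)-5-[(tert-butyldimethylsilyl)oxy]-3-oxo-2-[(4E)-2,5,9-trimethyldeca-4,8-dienoyl]hexanoate | CC(C)=CCC/C(C)=C/CC(C)C(=O)C(C(=O)OC)C(=O)C[C@H](C)O[Si](C)(C)C(C)(C)C
F3 | step 8 | methyl (5S)-5-hydroxy-3-oxo-2-[(4E)-2,5,9-trimethyldeca-4,8-dienoyl]hexanoate | CC(C)=CCC/C(C)=C/CC(C)C(=O)C(C(=O)OC)C(=O)C[C@H](C)O
F4 | step 8 | methyl (2S)-6-[(4E)-5,9-dimethyldeca-4,8-dien-2-yl]-2-methyl-4-oxo-3,4-dihydro-2H-pyran-5-carboxylate | CC(C)=CCC/C(C)=C/CC(C)C1=C(C(=O)OC)C(=O)C[C@H](C)O1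
F5 | step 8 | methyl (2S)-6-[(4E)-5,9-dimethyl-2-(5-methylhex-4-enoyl)deca-4,8-dien-2-yl]-2-methyl-4-oxo-3,4-dihydro-2H-pyran-5-carboxylate | CC(C)=CCC/C(C)=C/CC(C)(C(=O)CCC=C(C)C)C1=C(C(=O)OC)C(=O)C[C@H](C)O1
F6 | step 8 | (2S,8S)-8-[(2E)-3,7-dimethylocta-2,6-dien-1-yl]-5-hydroxy-2,8-dimethyl-6-(3-methylbut-2-en-1-yl)-2,3-dihydro-4H-chromene-4,7(8H)-dione | CC(C)=CCC/C(C)=C/C[C@]1(C)C(=O)C(CC=C(C)C)=C(O)C2=C1O[C@@H](C)CC2=O
F7 | step 6 | 5-methylhex-4-enoyl chloride | CC(C)=CCCC(=O)Cl
F8 | step 6 | 5-methylhexa-1,4-dien-1-one | CC(C)=CCC=C=O
F9 | step 4 | methyl (4E)-3-oxo-2-propanoylhex-4-enoate | CCC(=O)C(C(=O)OC)C(=O)/C=C/C
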